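**Retrosynthetic overview** (ring carbons of the target: C1 = quaternary carbon, C2 = aryl-bearing CH, C3=C4(Me), C5, C6)
1. Both pyranone rings are made last: double ortho-formylation of a bis-phenol, then annulation with Ph3P=C=C=O.
2. The cyclohexene ring is closed at C3=C4 by ring-closing metathesis; the (E)-styryl bond comes from a Heck arylation of a vinyl group on C1.
3. The quaternary centre C1 is set by methylation of a β-aryl-γ-butyrolactone enolate anti to the aryl group (control from C2).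
4. Key step: the C1–C2 bond and the C2 stereocentre come from the amine-catalysed asymmetric Michael addition of aldehyde 7 to nitrostyrene 4.
5. Ring order: temporary γ-lactone, then cyclohexene, then the two coumarin lactones.

Assumption: 1, 5, 19 and all reagents are purchased, and the (S)-prolinol catalyst shows its usual facial sense with nitrostyrene 4 (syn adduct, 2R,3S).
Abbreviation: ArSi = 2-methoxy-4-[(triisopropylsilyl)oxy]phenyl.

**Step 1**
Reactants: 1 4-hydroxy-2-methoxybenzaldehyde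
Product: 2 2-methoxy-4-[(triisopropylsilyl)oxy]benzaldehyde
Conditions: iPr3SiCl (1.1 equiv), imidazole (2.2 equiv), DMF, 0 °C to rt
Reagents that add atoms: chlorotriisopropylsilane, CC(C)[Si](Cl)(C(C)C)C(C)C
Why: O-silylation of the phenol gives a bulky silyl ether that survives the later basic, hydride and palladium steps and is removed by fluoride.

**Step 2**
Reactants: 2 2-methoxy-4-[(triisopropylsilyl)oxy]benzaldehyde
Product: 4 (E)-1-ArSi-2-nitroethene, via nitro alcohol 3 (not isolated)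
Conditions: MeNO2 (solvent), NH4OAc (0.3 equiv), 80 °C
Reagents that add atoms: nitromethane, C[N+](=O)[O-]
Why: Henry (nitroaldol) addition followed by dehydration in the flask gives the conjugated nitroalkene as the (E)-isomer only.

**Step 3**
Reactants: 5 methyl 5-oxohexanoate
Product: 6 methyl 4-(2-methyl-1,3-dioxolan-2-yl)butanoate
Conditions: HOCH2CH2OH (1.5 equiv), p-TsOH·H2O (2 mol %), toluene, reflux, Dean–Stark trap
Reagents that add atoms: ethylene glycol, OCCO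
Why: Acid-catalysed ketalisation driven by water removal masks the methyl ketone that later becomes C4 and its methyl group.

**Step 4**
Reactants: 6 methyl 4-(2-methyl-1,3-dioxolan-2-yl)butanoate
Product: 7 4-(2-methyl-1,3-dioxolan-2-yl)butanal
Conditions: iBu2AlH (1.05 equiv), CH2Cl2, −78 °C; aqueous KNaC4H4O6
Reagents that add atoms: none
Why: Partial hydride reduction of the ester stops at the aluminium hemiacetal at −78 °C, which gives the aldehyde on work-up.

**Step 5**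
Reactants: 4 (E)-1-ArSi-2-nitroethene; 7 4-(2-methyl-1,3-dioxolan-2-yl)butanal (1.5 equiv)
Product: 8 (2R,3S)-3-ArSi-2-[2-(2-methyl-1,3-dioxolan-2-yl)ethyl]-4-nitrobutanal
Conditions: (S)-α,α-diphenylprolinol trimethylsilyl ether (10 mol %), PhCO2H (10 mol %), toluene, 0 °C to rt
Reagents that add atoms: none
Why: Enamine-catalysed asymmetric Michael addition of an aldehyde to a nitroalkene, in which the diphenyl(silyloxy)methyl group blocks one enamine face and the synclinal transition state gives the syn adduct, so C2 is fixed as required (C1 is set only provisionally and is re-set in step 10).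

**Step 6**
Reactants: 8 (2R,3S)-3-ArSi-2-[2-(2-methyl-1,3-dioxolan-2-yl)ethyl]-4-nitrobutanal
Product: 9 (2R,3S)-3-ArSi-2-[2-(2-methyl-1,3-dioxolan-2-yl)ethyl]-4-nitrobutanoic acid
Conditions: NaClO2 (3 equiv), NaH2PO4 (3 equiv), 2-methyl-2-butene (10 equiv), t-BuOH/H2O, 0 °C to rt
Reagents that add atoms: sodium chlorite, [Na+].[O-]Cl=O
Why: Pinnick oxidation converts only the aldehyde into the acid, and the alkene scavenger removes HOCl before it can chlorinate the electron-rich arene.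

**Step 7**
Reactants: 9 (2R,3S)-3-ArSi-2-[2-(2-methyl-1,3-dioxolan-2-yl)ethyl]-4-nitrobutanoic acid
Product: 10 methyl (2R,3S)-3-ArSi-2-[2-(2-methyl-1,3-dioxolan-2-yl)ethyl]-4-nitrobutanoate
Conditions: Me3SiCHN2 (1.3 equiv), toluene/MeOH 4:1, 0 °C
Reagents that add atoms: (trimethylsilyl)diazomethane, C[Si](C)(C)C=[N+]=[N-]
Why: Esterification with a diazoalkane is neutral, so the acidic CH2NO2 group is not alkylated.

**Step 8**
Reactants: 10 methyl (2R,3S)-3-ArSi-2-[2-(2-methyl-1,3-dioxolan-2-yl)ethyl]-4-nitrobutanoate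
Product: 12 (2S,3R)-2-ArSi-3-(methoxycarbonyl)-5-(2-methyl-1,3-dioxolan-2-yl)pentanoic acid, via nitrolic acid 11 (not isolated)
Conditions: NaNO2 (3 equiv), AcOH (10 equiv), DMSO, 35 °C
Reagents that add atoms: sodium nitrite, [Na+].[O-]N=O; water, O
Why: Oxidative Nef-type conversion of the primary nitroalkane into a carboxylic acid by nitrosation to the nitrolic acid and hydrolysis, in a weakly acidic medium that leaves the α-aryl stereocentre, the ketal and the ester alone.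

**Step 9**
Reactants: 12 (2S,3R)-2-ArSi-3-(methoxycarbonyl)-5-(2-methyl-1,3-dioxolan-2-yl)pentanoic acid
Product: 14 (3R,4S)-4-ArSi-3-[2-(2-methyl-1,3-dioxolan-2-yl)ethyl]oxolan-2-one (trans), via hydroxy ester 13 (not isolated)
Conditions: BH3·SMe2 (1.5 equiv), THF, 0 °C to rt; MeOH; then DBU (10 mol %), toluene, 50 °C
Reagents that add atoms: none
Why: Borane reduces the carboxylic acid chemoselectively beside the methyl ester, and the resulting γ-hydroxy ester lactonises by transesterification without any base touching C2.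

**Step 10**
Reactants: 14 (3R,4S)-4-ArSi-3-[2-(2-methyl-1,3-dioxolan-2-yl)ethyl]oxolan-2-one
Product: 16 (3S,4R)-4-ArSi-3-methyl-3-[2-(2-methyl-1,3-dioxolan-2-yl)ethyl]oxolan-2-one, via lithium enolate 15 (not isolated)
Conditions: LiN(iPr)2 (1.15 equiv), THF, −78 °C; MeI (3 equiv), −78 to −30 °C
Reagents that add atoms: iodomethane, CI
Why: Enolate alkylation in which MeI attacks the planar lactone enolate on the face anti to the neighbouring aryl group, so the methyl group ends trans to the aryl and the quaternary centre C1 is set by substrate control from C2.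

**Step 11**
Reactants: 16 (3S,4R)-4-ArSi-3-methyl-3-[2-(2-methyl-1,3-dioxolan-2-yl)ethyl]oxolan-2-one
Product: 17 (3S,4R)-4-ArSi-3-methyl-3-[2-(2-methyl-1,3-dioxolan-2-yl)ethyl]oxolan-2-ol (both anomers)
Conditions: iBu2AlH (1.3 equiv), CH2Cl2, −78 °C; aqueous KNaC4H4O6
Reagents that add atoms: none
Why: Partial hydride reduction of the lactone gives the lactol, which differentiates the two oxygenated carbons for the next step.

**Step 12**
Reactants: 17 (3S,4R)-4-ArSi-3-methyl-3-[2-(2-methyl-1,3-dioxolan-2-yl)ethyl]oxolan-2-ol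
Product: 18 (2S,3R)-2-ArSi-3-methyl-3-[2-(2-methyl-1,3-dioxolan-2-yl)ethyl]pent-4-en-1-ol
Conditions: Ph3PCH3Br (3.5 equiv), KN(SiMe3)2 (3.3 equiv), THF, 0 °C to 60 °C
Reagents that add atoms: methyltriphenylphosphonium bromide, C[P+](c1ccccc1)(c1ccccc1)c1ccccc1.[Br-]
Why: Wittig methylenation of the open hydroxy-aldehyde form of the lactol turns the former lactone carbon into the vinyl group on C1 and frees the C3 alcohol, with no stereocentre at risk because C1 is quaternary.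

**Step 13**
Reactants: 19 4-bromo-3-methoxyphenol
Product: 20 (4-bromo-3-methoxyphenoxy)triisopropylsilane
Conditions: iPr3SiCl (1.1 equiv), imidazole (2.2 equiv), DMF, rt
Reagents that add atoms: chlorotriisopropylsilane, CC(C)[Si](Cl)(C(C)C)C(C)C
Why: O-silylation gives the aryl bromide the same phenol protection as the first aryl unit.

**Step 14**
Reactants: 18 (2S,3R)-2-ArSi-3-methyl-3-[2-(2-methyl-1,3-dioxolan-2-yl)ethyl]pent-4-en-1-ol; 20 (4-bromo-3-methoxyphenoxy)triisopropylsilane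
Product: 21 (2S,3R,4E)-2,5-bis(ArSi)-3-methyl-3-[2-(2-methyl-1,3-dioxolan-2-yl)ethyl]pent-4-en-1-ol
Conditions: Pd2(dba)3 (2.5 mol %), [HP(t-Bu)3]BF4 (10 mol %), Cy2NMe (1.5 equiv), 1,4-dioxane, 90 °C
Reagents that add atoms: none
Why: Mizoroki–Heck arylation puts the aryl group on the terminal CH2, and β-hydride elimination can only use the benzylic hydrogens because C1 has none, so only the (E)-styrene forms and the double bond cannot migrate.

**Step 15**
Reactants: 21 (2S,3R,4E)-2,5-bis(ArSi)-3-methyl-3-[2-(2-methyl-1,3-dioxolan-2-yl)ethyl]pent-4-en-1-ol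
Product: 22 (5R,6S)-6-ArSi-5-[(E)-2-ArSi-ethenyl]-7-hydroxy-5-methylheptan-2-one
Conditions: pyridinium p-toluenesulfonate (20 mol %), acetone/H2O 10:1, 50 °C
Reagents that add atoms: water, O
Why: Mild acid-catalysed ketal hydrolysis frees the methyl ketone, with an acid too weak to protonate the electron-rich styrene or cleave the aryl silyl ethers.

**Step 16**
Reactants: 22 (5R,6S)-6-ArSi-5-[(E)-2-ArSi-ethenyl]-7-hydroxy-5-methylheptan-2-one
Product: 23 (2S,3R)-2-ArSi-3-[(E)-2-ArSi-ethenyl]-3-methyl-6-oxoheptanal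
Conditions: Dess–Martin periodinane (1.3 equiv), CH2Cl2, 0 °C to rt
Reagents that add atoms: none
Why: Dess–Martin oxidation gives the aldehyde without base, which keeps the α-aryl stereocentre C2 intact.

**Step 17**
Reactants: 23 (2S,3R)-2-ArSi-3-[(E)-2-ArSi-ethenyl]-3-methyl-6-oxoheptanal
Product: 25 (5R,6S)-6-ArSi-5-[(E)-2-ArSi-ethenyl]-2,5-dimethylocta-1,7-diene, via keto alkene 24 (not isolated)
Conditions: Ph3PCH3Br (3.5 equiv), KN(SiMe3)2 (3.3 equiv), THF; 23 added at −78 °C, then to rt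
Reagents that add atoms: methyltriphenylphosphonium bromide, C[P+](c1ccccc1)(c1ccccc1)c1ccccc1.[Br-]
Why: Double Wittig methylenation in which the aldehyde reacts within minutes at −78 °C, faster than enolisation at C2, and the methyl ketone follows on warming.

**Step 18**
Reactants: 25 (5R,6S)-6-ArSi-5-[(E)-2-ArSi-ethenyl]-2,5-dimethylocta-1,7-diene
Product: 26 (3S,4R)-3-ArSi-4-[(E)-2-ArSi-ethenyl]-1,4-dimethylcyclohex-1-ene
Conditions: second-generation Grubbs catalyst (H2IMes)(PCy3)Cl2Ru=CHPh (5 mol %), CH2Cl2 (0.01 M), 40 °C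
Reagents that add atoms: none
Why: Ring-closing olefin metathesis between the vinyl group and the 1,1-disubstituted alkene forms the six-membered ring with the trisubstituted C3=C4 bond, while the hindered internal styryl alkene stays out and loss of ethene drives the reaction.

**Step 19**
Reactants: 26 (3S,4R)-3-ArSi-4-[(E)-2-ArSi-ethenyl]-1,4-dimethylcyclohex-1-ene
Product: 27 (3S,4R)-3-(4-hydroxy-2-methoxyphenyl)-4-[(E)-2-(4-hydroxy-2-methoxyphenyl)ethenyl]-1,4-dimethylcyclohex-1-ene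
Conditions: Bu4NF (2.4 equiv), THF, 0 °C
Reagents that add atoms: none
Why: Fluoride-induced desilylation frees both phenols under conditions that do not touch the alkenes.

**Step 20**
Reactants: 27 (3S,4R)-3-(4-hydroxy-2-methoxyphenyl)-4-[(E)-2-(4-hydroxy-2-methoxyphenyl)ethenyl]-1,4-dimethylcyclohex-1-ene
Product: 29 (3S,4R)-3-(5-formyl-4-hydroxy-2-methoxyphenyl)-4-[(E)-2-(5-formyl-4-hydroxy-2-methoxyphenyl)ethenyl]-1,4-dimethylcyclohex-1-ene, via bis(benzyl alcohol) 28 (not isolated)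
Conditions: MgCl2 (4 equiv), Et3N (8 equiv), (CH2O)n (14 equiv), THF, reflux; 1 M HCl work-up
Reagents that add atoms: paraformaldehyde (as formaldehyde), C=O
Why: Magnesium-phenoxide-directed ortho-formylation (Casnati–Skattebøl) adds formaldehyde at the free ortho position para to the methoxy group of each phenol, and the salicyl alcohol is oxidised to the aldehyde by hydride transfer to a second formaldehyde.

**Step 21**
Reactants: 29 (3S,4R)-3-(5-formyl-4-hydroxy-2-methoxyphenyl)-4-[(E)-2-(5-formyl-4-hydroxy-2-methoxyphenyl)ethenyl]-1,4-dimethylcyclohex-1-ene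
Product: 31 6-[(E)-2-[(1R,2S)-2-(7-methoxy-2-oxo-2H-chromen-6-yl)-1,4-dimethylcyclohex-3-en-1-yl]ethenyl]-7-methoxy-2H-chromen-2-one, via bis(ester ylide) 30 (not isolated)
Conditions: Ph3P=C=C=O (2.4 equiv), toluene, 100 °C
Reagents that add atoms: (triphenylphosphoranylidene)ketene, O=C=C=P(c1ccccc1)(c1ccccc1)c1ccccc1
Why: Each phenol adds to the ketene ylide to give an aryl ester phosphorane that closes by intramolecular Wittig reaction onto the ortho aldehyde, which builds each coumarin ring directly below the temperature at which the cyclohexene core could rearrange.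

**Compound list**
1 | 4-hydroxy-2-methoxybenzaldehyde | COc1cc(O)ccc1C=O | starting material
2 | 2-methoxy-4-[(triisopropylsilyl)oxy]benzaldehyde | COc1cc(O[Si](C(C)C)(C(C)C)C(C)C)ccc1C=O | intermediate
3 | 1-ArSi-2-nitroethan-1-ol (racemic) | COc1cc(O[Si](C(C)C)(C(C)C)C(C)C)ccc1C(O)C[N+](=O)[O-] | intermediate
4 | (E)-1-ArSi-2-nitroethene | COc1cc(O[Si](C(C)C)(C(C)C)C(C)C)ccc1/C=C/[N+](=O)[O-] | intermediate
5 | methyl 5-oxohexanoate | COC(=O)CCCC(C)=O | starting material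
6 | methyl 4-(2-methyl-1,3-dioxolan-2-yl)butanoate | COC(=O)CCCC1(C)OCCO1 | intermediate
7 | 4-(2-methyl-1,3-dioxolan-2-yl)butanal | O=CCCCC1(C)OCCO1 | intermediate
8 | (2R,3S)-3-ArSi-2-[2-(2-methyl-1,3-dioxolan-2-yl)ethyl]-4-nitrobutanal | O=C[C@H](CCC1(C)OCCO1)[C@H](C[N+](=O)[O-])c1ccc(O[Si](C(C)C)(C(C)C)C(C)C)cc1OC | intermediate
9 | (2R,3S)-3-ArSi-2-[2-(2-methyl-1,3-dioxolan-2-yl)ethyl]-4-nitrobutanoic acid | OC(=O)[C@H](CCC1(C)OCCO1)[C@H](C[N+](=O)[O-])c1ccc(O[Si](C(C)C)(C(C)C)C(C)C)cc1OC | intermediate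
10 | methyl (2R,3S)-3-ArSi-2-[2-(2-methyl-1,3-dioxolan-2-yl)ethyl]-4-nitrobutanoate | COC(=O)[C@H](CCC1(C)OCCO1)[C@H](C[N+](=O)[O-])c1ccc(O[Si](C(C)C)(C(C)C)C(C)C)cc1OC | intermediate
11 | methyl (2R,3S)-3-ArSi-4-(hydroxyimino)-2-[2-(2-methyl-1,3-dioxolan-2-yl)ethyl]-4-nitrobutanoate (nitrolic acid) | COC(=O)[C@H](CCC1(C)OCCO1)[C@H](C(=NO)[N+](=O)[O-])c1ccc(O[Si](C(C)C)(C(C)C)C(C)C)cc1OC | intermediate
12 | (2S,3R)-2-ArSi-3-(methoxycarbonyl)-5-(2-methyl-1,3-dioxolan-2-yl)pentanoic acid | COC(=O)[C@H](CCC1(C)OCCO1)[C@H](C(=O)O)c1ccc(O[Si](C(C)C)(C(C)C)C(C)C)cc1OC | intermediate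
13 | methyl (2R,3S)-3-ArSi-4-hydroxy-2-[2-(2-methyl-1,3-dioxolan-2-yl)ethyl]butanoate | COC(=O)[C@H](CCC1(C)OCCO1)[C@H](CO)c1ccc(O[Si](C(C)C)(C(C)C)C(C)C)cc1OC | intermediate
14 | (3R,4S)-4-ArSi-3-[2-(2-methyl-1,3-dioxolan-2-yl)ethyl]oxolan-2-one | O=C1OC[C@H](c2ccc(O[Si](C(C)C)(C(C)C)C(C)C)cc2OC)[C@H]1CCC3(C)OCCO3 | intermediate
15 | lithium (4R)-4-ArSi-3-[2-(2-methyl-1,3-dioxolan-2-yl)ethyl]-4,5-dihydrofuran-2-olate | [Li]OC1=C(CCC3(C)OCCO3)[C@@H](c2ccc(O[Si](C(C)C)(C(C)C)C(C)C)cc2OC)CO1 | intermediate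
16 | (3S,4R)-4-ArSi-3-methyl-3-[2-(2-methyl-1,3-dioxolan-2-yl)ethyl]oxolan-2-one (methyl trans to aryl) | O=C1OC[C@H](c2ccc(O[Si](C(C)C)(C(C)C)C(C)C)cc2OC)[C@]1(C)CCC3(C)OCCO3 | intermediate
17 | (3S,4R)-4-ArSi-3-methyl-3-[2-(2-methyl-1,3-dioxolan-2-yl)ethyl]oxolan-2-ol (both anomers) | OC1OC[C@H](c2ccc(O[Si](C(C)C)(C(C)C)C(C)C)cc2OC)[C@]1(C)CCC3(C)OCCO3 | intermediate
18 | (2S,3R)-2-ArSi-3-methyl-3-[2-(2-methyl-1,3-dioxolan-2-yl)ethyl]pent-4-en-1-ol | OC[C@H](c1ccc(O[Si](C(C)C)(C(C)C)C(C)C)cc1OC)[C@@](C)(C=C)CCC1(C)OCCO1 | intermediate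
19 | 4-bromo-3-methoxyphenol | COc1cc(O)ccc1Br | starting material
20 | (4-bromo-3-methoxyphenoxy)triisopropylsilane | COc1cc(O[Si](C(C)C)(C(C)C)C(C)C)ccc1Br | intermediate
21 | (2S,3R,4E)-2,5-bis(ArSi)-3-methyl-3-[2-(2-methyl-1,3-dioxolan-2-yl)ethyl]pent-4-en-1-ol | OC[C@H](c1ccc(O[Si](C(C)C)(C(C)C)C(C)C)cc1OC)[C@@](C)(/C=C/c1ccc(O[Si](C(C)C)(C(C)C)C(C)C)cc1OC)CCC1(C)OCCO1 | intermediate
22 | (5R,6S)-6-ArSi-5-[(E)-2-ArSi-ethenyl]-7-hydroxy-5-methylheptan-2-one | OC[C@H](c1ccc(O[Si](C(C)C)(C(C)C)C(C)C)cc1OC)[C@@](C)(/C=C/c1ccc(O[Si](C(C)C)(C(C)C)C(C)C)cc1OC)CCC(C)=O | intermediate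
23 | (2S,3R)-2-ArSi-3-[(E)-2-ArSi-ethenyl]-3-methyl-6-oxoheptanal | O=C[C@H](c1ccc(O[Si](C(C)C)(C(C)C)C(C)C)cc1OC)[C@@](C)(/C=C/c1ccc(O[Si](C(C)C)(C(C)C)C(C)C)cc1OC)CCC(C)=O | intermediate
24 | (5R,6S)-6-ArSi-5-[(E)-2-ArSi-ethenyl]-5-methyloct-7-en-2-one | C=C[C@H](c1ccc(O[Si](C(C)C)(C(C)C)C(C)C)cc1OC)[C@@](C)(/C=C/c1ccc(O[Si](C(C)C)(C(C)C)C(C)C)cc1OC)CCC(C)=O | intermediate
25 | (5R,6S)-6-ArSi-5-[(E)-2-ArSi-ethenyl]-2,5-dimethylocta-1,7-diene | C=C[C@H](c1ccc(O[Si](C(C)C)(C(C)C)C(C)C)cc1OC)[C@@](C)(/C=C/c1ccc(O[Si](C(C)C)(C(C)C)C(C)C)cc1OC)CCC(C)=C | intermediate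
26 | (3S,4R)-3-ArSi-4-[(E)-2-ArSi-ethenyl]-1,4-dimethylcyclohex-1-ene | CC1=C[C@H](c2ccc(O[Si](C(C)C)(C(C)C)C(C)C)cc2OC)[C@@](C)(/C=C/c2ccc(O[Si](C(C)C)(C(C)C)C(C)C)cc2OC)CC1 | intermediate
27 | (3S,4R)-3-(4-hydroxy-2-methoxyphenyl)-4-[(E)-2-(4-hydroxy-2-methoxyphenyl)ethenyl]-1,4-dimethylcyclohex-1-ene | CC1=C[C@H](c2ccc(O)cc2OC)[C@@](C)(/C=C/c2ccc(O)cc2OC)CC1 | intermediate
28 | (3S,4R)-3-[4-hydroxy-5-(hydroxymethyl)-2-methoxyphenyl]-4-[(E)-2-[4-hydroxy-5-(hydroxymethyl)-2-methoxyphenyl]ethenyl]-1,4-dimethylcyclohex-1-ene | CC1=C[C@H](c2cc(CO)c(O)cc2OC)[C@@](C)(/C=C/c2cc(CO)c(O)cc2OC)CC1 | intermediate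
29 | (3S,4R)-3-(5-formyl-4-hydroxy-2-methoxyphenyl)-4-[(E)-2-(5-formyl-4-hydroxy-2-methoxyphenyl)ethenyl]-1,4-dimethylcyclohex-1-ene | CC1=C[C@H](c2cc(C=O)c(O)cc2OC)[C@@](C)(/C=C/c2cc(C=O)c(O)cc2OC)CC1 | intermediate
30 | bis[(triphenylphosphoranylidene)acetate] ester of the two phenols of 29 | CC1=C[C@H](c2cc(C=O)c(OC(=O)C=P(c3ccccc3)(c3ccccc3)c3ccccc3)cc2OC)[C@@](C)(/C=C/c2cc(C=O)c(OC(=O)C=P(c3ccccc3)(c3ccccc3)c3ccccc3)cc2OC)CC1 | intermediate
31 | 6-[(E)-2-[(1R,2S)-2-(7-methoxy-2-oxo-2H-chromen-6-yl)-1,4-dimethylcyclohex-3-en-1-yl]ethenyl]-7-methoxy-2H-chromen-2-one | COc1cc2oc(=O)ccc2cc1/C=C/[C@@]1(C)CCC(C)=C[C@@H]1c1cc2ccc(=O)oc2cc1OC | target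

**Count and risk**
Total step count: 21.
Longest linear sequence: 18 steps (1 to 31 through steps 1, 2, 5–12 and 14–21).

Steps most likely to fail:

Step 8 (oxidative Nef in a nitrosating medium beside an electron-rich arene and a ketal). The fallback sets out from 10 and comes back at 14. The nitronate of 10 (NaOMe, MeOH, 0 °C) is run into buffered aqueous TiCl3/NH4OAc (pH about 5) for a reductive Nef reaction. The resulting aldehyde ester methyl (2R,3S)-3-ArSi-2-[2-(2-methyl-1,3-dioxolan-2-yl)ethyl]-4-oxobutanoate F1 is not stored but reduced at once with NaBH4 (MeOH, −20 °C) to hydroxy ester 13, which lactonises to 14 as in step 9.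

Step 14 (Heck reaction of a vinyl group on a quaternary carbon with an electron-rich aryl bromide). The fallback sets out from lactol 17 and comes back at 21, so it replaces steps 12 and 14. Aldehyde 2 is reduced with NaBH4 (MeOH, 0 °C) to {2-methoxy-4-[(triisopropylsilyl)oxy]phenyl}methanol F2. ZnI2 and P(OEt)3 (toluene, reflux) turn this into diethyl ({2-methoxy-4-[(triisopropylsilyl)oxy]phenyl}methyl)phosphonate F3. Horner–Wadsworth–Emmons olefination of 17 with the sodium salt of F3 (NaH, THF, 0 to 60 °C) gives 21 directly as the (E)-styrene.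

Step 17 (an α-aryl aldehyde beside a methyl ketone under a basic ylide can epimerise at C2 or undergo aldol reaction). The fallback sets out from 23 and comes back at 26, so it replaces steps 17 and 18. SmI2 (THF, −78 °C to rt) joins the aldehyde and ketone carbons of 23 in an intramolecular pinacol coupling to the cis-diol (3S,4R)-3-ArSi-4-[(E)-2-ArSi-ethenyl]-1,4-dimethylcyclohexane-1,2-diol F4. 1,1'-Thiocarbonyldiimidazole (toluene, 80 °C) gives the cyclic thiocarbonate (4S,5R)-4-ArSi-5-[(E)-2-ArSi-ethenyl]-5,7a-dimethylhexahydro-1,3-benzodioxole-2-thione F5. P(OMe)3 (110 °C) then performs the Corey–Winter elimination to cyclohexene 26.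

**Further compounds**
F1 | step 8 | methyl (2R,3S)-3-ArSi-2-[2-(2-methyl-1,3-dioxolan-2-yl)ethyl]-4-oxobutanoate | COC(=O)[C@H](CCC1(C)OCCO1)[C@H](C=O)c1ccc(O[Si](C(C)C)(C(C)C)C(C)C)cc1OC
F2 | step 14 | {2-methoxy-4-[(triisopropylsilyl)oxy]phenyl}methanol | COc1cc(O[Si](C(C)C)(C(C)C)C(C)C)ccc1CO
F3 | step 14 | diethyl ({2-methoxy-4-[(triisopropylsilyl)oxy]phenyl}methyl)phosphonate | CCOP(=O)(OCC)Cc1ccc(O[Si](C(C)C)(C(C)C)C(C)C)cc1OC
F4 | step 17 | (3S,4R)-3-ArSi-4-[(E)-2-ArSi-ethenyl]-1,4-dimethylcyclohexane-1,2-diol (cis-diol, C1 and C2 not assigned) | CC1(O)C(O)[C@H](c2ccc(O[Si](C(C)C)(C(C)C)C(C)C)cc2OC)[C@@](C)(/C=C/c2ccc(O[Si](C(C)C)(C(C)C)C(C)C)cc2OC)CC1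
F5 | step 17 | (4S,5R)-4-ArSi-5-[(E)-2-ArSi-ethenyl]-5,7a-dimethylhexahydro-1,3-benzodioxole-2-thione (cis ring fusion) | CC12OC(=S)OC1[C@H](c1ccc(O[Si](C(C)C)(C(C)C)C(C)C)cc1OC)[C@@](C)(/C=C/c1ccc(O[Si](C(C)C)(C(C)C)C(C)C)cc1OC)CC2
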